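In a one-step world a catalyst turns over unchanged, and a low yield calls for a longer run; this flask also has a poisoning step and a competing substrate.

starting material 0.11 M; partner 2.00 equiv; second substrate 1.00 equiv; free catalyst 0.2 mol%; impurity 0.24 mM; time 10 min

    starting material + partner + free catalyst → free catalyst + target (k1 = 16000 L² mol⁻² s⁻¹)
    second substrate + partner + free catalyst → free catalyst + second product (k2 = 45000 L² mol⁻² s⁻¹)
    partner → decomposed reagent (k3 = 0.0031 s⁻¹)
    free catalyst + impurity → spent catalyst (k4 = 2200 L mol⁻¹ s⁻¹)

- amount of target at 10 min, in percent of the starting material charged
- amount of target if the flask were left three thousand times as long, in percent of the starting material charged

The next run must vary either time or loading, and the balance of the smallest charge points the way. Free catalyst stands at 0.220 mM and impurity at 0.24 mM, which is more, so poisoning can consume the catalyst and still leave 0.0200 mM of impurity.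

Integrating free catalyst over time along the poisoning step gives ln(impurity charged / impurity excess) divided by the poisoning constant. Multiplied by the target-step constant and the starting material charged, this is 1.99: the catalyst budget. The late catalyst lifetime, 22.7 s, is shorter than both the partner half-life of 3.7 min and the 10 min allowed, so this reckoning omits decomposition and the budget carries no clock.

Measured against the budget, the fraction of starting material left falls in proportion to itself and to the partner, in units of the starting charge. With decomposition omitted, partner at 2.00 equiv stays equal in this reckoning to starting material left plus second substrate left, and second substrate, with the larger constant, is taken to stay below starting material, so the reckoned partner lies between one and two times the starting material left. One gives the low end of the reckoning, budget/(1 + budget), or 66.5%. Two gives its high end, 79.9%. The selectivity factor of 2.81 favours second substrate, so my reckoning commits to the lower part of that range for both questions. The plate should therefore step loading against impurity and leave the time.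

The forecast gives 70.5% and 70.5%, on the ground that “the catalyst is dead within about a minute”.

This flask gives 70.9% and 70.9%, in the lower part of the reckoned range. In this flask, of the turnover up to 10 min, half of the second substrate's is done by 0.424 s and half of the decomposition's by 2.73 min, and at 5.00 min free catalyst stands at 0% with 29.1% of the starting material left. In the neighbour flask with 9.6 × 10⁻⁴ M of impurity, the budget is 0.208, which reckons 17.2% to 29.4% of target; that flask gives 26.6%.

(The constants are made up; the run is a simulation.)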